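## Retrosynthetic overview

1. Acid 12 comes from its ethyl ester 11 by saponification; 11 comes from the open-chain phenol 9 in one oxidative operation that makes the O1–C8a bond (chroman numbering: O1, C2, C3, C4, C4a, C5–C8, C8a).
2. Enabling feature: on the benzene ring C8a lies para to the C6 hydroxyl, its neighbour C4a bears H while C8 bears the methyl, and O1 is held three carbons (C2–C3–C4) from the ring. A phenol oxidized at C6–OH is electrophilic at C8a, so O1 can close onto C8a while C4 is still attached there, and C4 then moves to C4a.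
3. Ring order: the benzene ring is bought (4-bromo-3-methylphenol 7); a transient five-membered oxaspiro ring is closed first (O1–C8a) and is enlarged in the same flask to the pyran ring.
4. Phenol 9 comes from vinyl carbinol 6 and 7 by hydroboration and B-alkyl Suzuki coupling.
5. Carbinol 6 comes from (R)-linalool 1, which supplies C2 with its methyl, its oxygen and its configuration; the chain is lengthened by E-selective allylic oxidation, bromination, cyanomethylation, reduction and E-selective Wittig olefination.

Key step: step 7

Assumption: (R)-(−)-linalool of high enantiomeric purity is purchasable; its carbinol carbon becomes C2, and since no bond to it is made or broken the 2R arrangement is carried through unchanged.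

## Route

Step 1
Reactants: 1 (R)-(−)-linalool
Product: 2 (2E,6R)-2,6-dimethylocta-2,7-diene-1,6-diol
Conditions: SeO2 (0.3 equiv), t-BuOOH (2 equiv), salicylic acid (0.1 equiv), CH2Cl2, 0 °C to rt
Reagents that add atoms: tert-butyl hydroperoxide, CC(C)(C)OO (its oxygen atom is passed on through SeO2, O=[Se]=O)
Why: SeO2 allylic oxidation (ene reaction, then [2,3]-sigmatropic rearrangement, with t-BuOOH as terminal oxidant) should attack the electron-rich trisubstituted alkene at its (E)-methyl group and leave the vinyl group, the tertiary alcohol and the stereocenter untouched, so the (E)-allylic alcohol is expected and no new stereocenter is formed.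

Step 2
Reactants: 2 (2E,6R)-2,6-dimethylocta-2,7-diene-1,6-diol
Product: 3 (3R,6E)-8-bromo-3,7-dimethylocta-1,6-dien-3-ol
Conditions: CBr4 (1.1 equiv), PPh3 (1.15 equiv), CH2Cl2, −20 to 0 °C
Reagents that add atoms: carbon tetrabromide, BrC(Br)(Br)Br
Why: Appel reaction, in which the primary allylic hydroxyl should be displaced (SN2 on its oxyphosphonium salt) far faster than the hindered tertiary hydroxyl, with the E geometry kept and no new stereocenter.

Step 3
Reactants: 3 (3R,6E)-8-bromo-3,7-dimethylocta-1,6-dien-3-ol
Product: 4 (4E,8R)-8-hydroxy-4,8-dimethyldeca-4,9-dienenitrile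
Conditions: MeCN (6 equiv), n-BuLi (5 equiv), THF, −78 °C; then 3 added slowly, −78 to −40 °C; aq. NH4Cl
Reagents that add atoms: acetonitrile, CC#N (as lithioacetonitrile)
Why: SN2 alkylation of lithioacetonitrile by the primary allylic bromide (cyanomethylation), run with excess nucleophile and inverse addition at low temperature so that the tertiary lithium alkoxide should not compete and dialkylation is suppressed; no new stereocenter.

Step 4
Reactants: 4 (4E,8R)-8-hydroxy-4,8-dimethyldeca-4,9-dienenitrile
Product: 5 (4E,8R)-8-hydroxy-4,8-dimethyldeca-4,9-dienal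
Conditions: i-Bu2AlH (2.3 equiv), CH2Cl2, −78 °C; then 1 M aq. HCl, 0 °C, brief
Reagents that add atoms: water, O (the aldehyde oxygen, on hydrolysis of the imine)
Why: Partial reduction of the nitrile by i-Bu2AlH to the N-aluminio imine (one further equivalent is taken up by the hydroxyl) and mild hydrolysis should give the aldehyde, the isolated alkenes being inert to the hydride at −78 °C; no new stereocenter.

Step 5
Reactants: 5 (4E,8R)-8-hydroxy-4,8-dimethyldeca-4,9-dienal
Product: 6 ethyl (2E,6E,10R)-10-hydroxy-2,6,10-trimethyldodeca-2,6,11-trienoate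
Conditions: Ph3P=C(CH3)CO2Et (1.3 equiv), CH2Cl2, rt
Reagents that add atoms: ethyl 2-(triphenylphosphoranylidene)propanoate, CCOC(=O)C(C)=P(c1ccccc1)(c1ccccc1)c1ccccc1
Why: Wittig olefination with a stabilized α-methyl ylide, which should give the (E)-2-methyl enoate; the free tertiary alcohol does not interfere and no stereocenter is formed.

Step 6
Reactants: 6 ethyl (2E,6E,10R)-10-hydroxy-2,6,10-trimethyldodeca-2,6,11-trienoate, 7 4-bromo-3-methylphenol
Product: 9 ethyl (2E,6E,10R)-10-hydroxy-12-(4-hydroxy-2-methylphenyl)-2,6,10-trimethyldodeca-2,6-dienoate, via B-alkyl-9-BBN adduct 8 (not isolated)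
Conditions: 9-BBN (1.5 equiv), THF, 0 °C to rt; then 7, Pd(OAc)2 (5 mol %), SPhos (10 mol %), K3PO4 (3 equiv), H2O, THF, 60 °C
Reagents that add atoms: none
Why: 9-BBN should add anti-Markovnikov to the only monosubstituted alkene (the trisubstituted alkenes and the enoate are far slower), and the B-alkyl Suzuki–Miyaura coupling, through oxidative addition of SPhos-ligated zerovalent palladium into the hindered C–Br bond of 7, joins C12 to the arene without touching the stereocenter.

Step 7
Reactants: 9 ethyl (2E,6E,10R)-10-hydroxy-12-(4-hydroxy-2-methylphenyl)-2,6,10-trimethyldodeca-2,6-dienoate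
Product: 11 ethyl (2E,6E)-9-[(2R)-6-hydroxy-2,8-dimethyl-3,4-dihydro-2H-chromen-2-yl]-2,6-dimethylnona-2,6-dienoate, via spirodienone 10 (not isolated)
Conditions: PhI(OAc)2 (1.05 equiv), HFIP/CH2Cl2 (1:9), 0 °C; then BF3·OEt2 (20 mol %), −20 to 0 °C, one pot
Reagents that add atoms: none
Why: Ligand exchange of the phenol at trivalent iodine and loss of PhI make the ring carbon para to the hydroxyl (the carbon that carries the side chain, future C8a) electrophilic, the tertiary hydroxyl attacks it ipso and forms the O1–C8a bond in spirodienone 10, and acid activation of the dienone carbonyl then drives a 1,2-shift of the ring CH2 (C4) from C8a to the neighbouring CH (future C4a), after which proton loss restores the benzene ring as the 6-hydroxychroman. The closest known reaction types are the PhI(OAc)2-mediated oxidative spiroetherification of 4-(3-hydroxyalkyl)phenols and the acid-promoted dienone–phenol (quinol ether) rearrangement of 1-oxaspiro[4.5]deca-6,9-dien-8-ones with ring expansion. The five-membered oxaspiro ring closes by 5-exo attack of oxygen on the para carbon (the three-carbon tether reaches no other electrophilic ring position), and the pyran ring arises from it by ring enlargement through the 1,2-alkyl shift. No lasting stereocenter is created: the spiro carbon of 10 is stereogenic only transiently and both epimers converge, while C2 keeps the R configuration brought in by linalool because no bond to it is made or broken. The step needs carbon rather than oxygen migration and a shift to the hydrogen-bearing neighbour rather than to the methyl-bearing one (future C8): carbon migration leaves an oxygen-stabilized cation at C8a, and only the shift to the unsubstituted carbon can end in proton loss and aromatization, whereas a shift toward the methyl-bearing carbon gives a blocked cation that can only return.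

Step 8
Reactants: 11 ethyl (2E,6E)-9-[(2R)-6-hydroxy-2,8-dimethyl-3,4-dihydro-2H-chromen-2-yl]-2,6-dimethylnona-2,6-dienoate
Product: 12 (2E,6E)-9-[(2R)-6-hydroxy-2,8-dimethyl-3,4-dihydro-2H-chromen-2-yl]-2,6-dimethylnona-2,6-dienoic acid
Conditions: LiOH·H2O (5 equiv), THF/MeOH/H2O (degassed), rt to 40 °C; then 1 M HCl to pH 3
Reagents that add atoms: lithium hydroxide, [Li+].[OH-] (supplies the carboxyl OH oxygen)
Why: Saponification (acyl–oxygen cleavage by hydroxide) of the conjugated ethyl ester under oxygen-free conditions, which the aryl alkyl ether, the phenol and both E alkenes should survive; no stereocenter is affected.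

## Compound list

1 | (R)-(−)-linalool, (3R)-3,7-dimethylocta-1,6-dien-3-ol | C=C[C@](C)(O)CCC=C(C)C | starting material
2 | (2E,6R)-2,6-dimethylocta-2,7-diene-1,6-diol | C=C[C@](C)(O)CC/C=C(\C)CO | intermediate
3 | (3R,6E)-8-bromo-3,7-dimethylocta-1,6-dien-3-ol | C=C[C@](C)(O)CC/C=C(\C)CBr | intermediate
4 | (4E,8R)-8-hydroxy-4,8-dimethyldeca-4,9-dienenitrile | C=C[C@](C)(O)CC/C=C(\C)CCC#N | intermediate
5 | (4E,8R)-8-hydroxy-4,8-dimethyldeca-4,9-dienal | C=C[C@](C)(O)CC/C=C(\C)CCC=O | intermediate
6 | ethyl (2E,6E,10R)-10-hydroxy-2,6,10-trimethyldodeca-2,6,11-trienoate | C=C[C@](C)(O)CC/C=C(\C)CC/C=C(\C)C(=O)OCC | intermediate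
7 | 4-bromo-3-methylphenol | Cc1cc(O)ccc1Br | starting material
8 | B-alkyl-9-BBN adduct of 6, boron on C12, carbinol carbon spatially unchanged (not isolated) | C1CC2CCCC(C1)B2CC[C@](C)(O)CC/C=C(\C)CC/C=C(\C)C(=O)OCC | intermediate
9 | ethyl (2E,6E,10R)-10-hydroxy-12-(4-hydroxy-2-methylphenyl)-2,6,10-trimethyldodeca-2,6-dienoate | Cc1cc(O)ccc1CC[C@](C)(O)CC/C=C(\C)CC/C=C(\C)C(=O)OCC | intermediate
10 | ethyl (2E,6E)-9-[(2R)-2,6-dimethyl-8-oxo-1-oxaspiro[4.5]deca-6,9-dien-2-yl]-2,6-dimethylnona-2,6-dienoate, both epimers at the spiro carbon (not isolated) | C/C(=C\CC[C@]1(C)CCC2(C=CC(=O)C=C2C)O1)CC/C=C(\C)C(=O)OCC | intermediate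
11 | ethyl (2E,6E)-9-[(2R)-6-hydroxy-2,8-dimethyl-3,4-dihydro-2H-chromen-2-yl]-2,6-dimethylnona-2,6-dienoate | C/C(=C\CC[C@]1(C)CCc2cc(O)cc(C)c2O1)CC/C=C(\C)C(=O)OCC | intermediate
12 | (2E,6E)-9-[(2R)-6-hydroxy-2,8-dimethyl-3,4-dihydro-2H-chromen-2-yl]-2,6-dimethylnona-2,6-dienoic acid | C/C(=C\CC[C@]1(C)CCc2cc(O)cc(C)c2O1)CC/C=C(\C)C(=O)O | target

## Step count and risks

Total step count: 8. Longest linear sequence: 8 steps (from 1).

**Step 7 (key step).** The 1,2-shift may run toward the methyl-bearing carbon, or oxygen may migrate instead of carbon, which would give isomeric chromanols. The acid may also ionize the tertiary C2–O bond (erosion of configuration) or protonate the trisubstituted alkenes. Fallback (sets out from 6 through its borane 8, returns at 11): the O1–C8a bond would be made at the quinone monoketal oxidation level with the chain already on C4a, so that no cationic shift is needed. Borane 8 is coupled under the step 6 conditions with commercially available 3-bromo-5-methylphenol to give ethyl (2E,6E,10R)-10-hydroxy-12-(3-hydroxy-5-methylphenyl)-2,6,10-trimethyldodeca-2,6-dienoate F1. Oxidation of this para-unsubstituted phenol with PhI(OAc)2 (2.2 equiv) in MeOH/CH2Cl2 at 0 °C (phenol to quinone monoketal oxidation; the released AcOH equilibrates the ketal carbon) is expected to give ethyl (2E,6E)-9-[(2R)-8a-methoxy-2,8-dimethyl-6-oxo-3,4,6,8a-tetrahydro-2H-chromen-2-yl]-2,6-dimethylnona-2,6-dienoate F2, in which the tethered tertiary hydroxyl and one methanol are both bound to C8a. Zn dust in AcOH/THF should then remove the methoxy group reductively and rearomatize to 11, as in the reduction of 8a-alkoxy chromenones of the vitamin E series; C2 is again never touched.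

**Step 6.** Oxidative addition into the electron-rich, ortho-substituted bromophenoxide may be slow, so that protodeboronation or β-hydride loss of the alkylborane, or slow attack of excess 9-BBN on the enoate, takes over. Fallback (sets out from 6 and 7, returns at 9): Mizoroki–Heck arylation of the vinyl carbinol of 6 with 7 (Pd(OAc)2, P(o-tol)3, Et3N, DMF, 90 °C) should give ethyl (2E,6E,10R,11E)-10-hydroxy-12-(4-hydroxy-2-methylphenyl)-2,6,10-trimethyldodeca-2,6,11-trienoate F3. Diimide (2-nitrobenzenesulfonyl hydrazide, Et3N, CH2Cl2, rt) should then saturate the 1,2-disubstituted styrenic alkene in preference to the trisubstituted alkenes and the trisubstituted enoate, giving 9.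

**Step 1.** Over-oxidation to the enal, competing oxidation at the allylic CH2, or stalling at low conversion may make the allylic oxidation inefficient. Fallback (sets out from 1, returns at 2): selective ozonolysis of the trisubstituted alkene of 1 (O3, CH2Cl2/MeOH, −78 °C, one equivalent, then Me2S) gives (4R)-4-hydroxy-4-methylhex-5-enal F4. Wittig olefination with Ph3P=C(CH3)CO2Et gives ethyl (2E,6R)-6-hydroxy-2,6-dimethylocta-2,7-dienoate F5, and i-Bu2AlH (3 equiv, CH2Cl2, −78 °C) reduces the ester to allylic alcohol 2 with the E geometry fixed by the olefination.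

Further compounds
F1 | step 7 | ethyl (2E,6E,10R)-10-hydroxy-12-(3-hydroxy-5-methylphenyl)-2,6,10-trimethyldodeca-2,6-dienoate | Cc1cc(O)cc(CC[C@](C)(O)CC/C=C(\C)CC/C=C(\C)C(=O)OCC)c1
F2 | step 7 | ethyl (2E,6E)-9-[(2R)-8a-methoxy-2,8-dimethyl-6-oxo-3,4,6,8a-tetrahydro-2H-chromen-2-yl]-2,6-dimethylnona-2,6-dienoate, both epimers at C8a | C/C(=C\CC[C@]1(C)CCC2=CC(=O)C=C(C)C2(OC)O1)CC/C=C(\C)C(=O)OCC
F3 | step 6 | ethyl (2E,6E,10R,11E)-10-hydroxy-12-(4-hydroxy-2-methylphenyl)-2,6,10-trimethyldodeca-2,6,11-trienoate | Cc1cc(O)ccc1/C=C/[C@](C)(O)CC/C=C(\C)CC/C=C(\C)C(=O)OCC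
F4 | step 1 | (4R)-4-hydroxy-4-methylhex-5-enal | C=C[C@](C)(O)CCC=O
F5 | step 1 | ethyl (2E,6R)-6-hydroxy-2,6-dimethylocta-2,7-dienoate | C=C[C@](C)(O)CC/C=C(\C)C(=O)OCC
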